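## Analysis of the target

The target (37) is a ten-membered carbocycle of the germacrane type. Its ring atoms are numbered here C1 (the CH that carries isopropenyl), C2, C3 and C4 (the ring olefin, C4 carrying CO2Me), C5, C6, C7 and C8 (the oxirane carbons, C8 also carrying the exocyclic carbon C11 as CH2–O–isobutyryl), C9 (CH–OAc) and C10. There are four stereocentres, C1 (S), C7 (R), C8 (S) and C9 (S). C7, C8 and C9 are contiguous: the oxirane is trans in the ring sense (C6 cis to C11, so it is the oxide of a ring-E C7=C8 olefin), and the C9 oxygen is threo to the oxirane oxygen. C1 stands alone, 1,3 to C9 across the C10 methylene. The C3=C4 enoate is ring-cis, (E) by CIP, with the ester trans to C2. Sensitive features are the oxirane between two acyloxy-bearing carbons (acyl migration and oxirane opening once C9–OH is free), the conjugated ester, two different O-acyl groups that must go on in order, and the isopropenyl group, which excludes hydrogenolysis and non-directed oxidation. The difficulty lies in closing a medium ring that holds two trisubstituted double-bond equivalents and in C1, which has no functional neighbour. The strategy rests on C1: it is a CH between two CH2 groups (C2 and C10) and an isopropenyl group, out of reach of C9, so it is made by a reagent-controlled union of three fragments at that one carbon.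

## Retrosynthetic reasoning

**37 to 35.** The C9 acetate is installed last, from alcohol 36, which comes from silyl ether 35. The C9 oxygen therefore stays masked through every basic and organometallic step, and only two operations are run on the finished ring.

**35 to 34.** The ring is opened at C3=C4 by an intramolecular Horner–Wadsworth–Emmons disconnection to aldehyde-phosphonate 34. This bond is chosen because a carbonyl olefination gives the enoate directly in its final position. The geometry it prefers (ester trans to C2) is also the ring-cis one, and no stereocentre is next to the reacting carbons.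

**34 to 30.** Aldehyde 34 comes from alcohol 33, and 33 from 32 by cleavage of the primary silyl ether at C3 in the presence of the hindered secondary one at C9. The oxirane of 32 is traced to allylic alcohol 30 through epoxy alcohol 31 (Sharpless asymmetric epoxidation, then acylation of the C11 hydroxyl). The epoxide is set in the open chain so that the chiral catalyst, not a ring conformation, decides the face. A directed oxidation also leaves the isopropenyl group alone. Direction from a free C9 hydroxyl would be expected to give the erythro, wrong isomer, so the C11 hydroxyl is the handle.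

**30 to 25.** Alcohol 30 comes from 29 by removal of the C11 protecting group. The phosphonate of 29 is introduced α to the ester of 26 through enolate 27 and phosphonite 28. Ester 26 is the methyl ester of acid 25. C4 thus becomes the olefination donor without a further carbon–carbon bond.

**25 to 22 and 23.** The C7=C8 bond is cut by a Wittig disconnection into ketone 22 and phosphonium salt 23. The salt brings C4 to C7 and the ester carbon in one piece. The α-alkoxy ketone is the substrate class for which the ylide substituent ends up cis to the alkoxymethyl carbon, which is the C6/C11 relationship the oxirane needs.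

**22 to 15.** Ketone 22 comes from carbinol 21, made by adding alkoxymethyllithium 20 (from stannane 19, itself from 18) to aldehyde 17. This forms C8–C11. Aldehyde 17 comes from alcohol 16, and 16 from benzyl ether 15. C8 and C9 are thus carried from the chiral pool and only the oxidation level at C8 is changed.

**15 to 3, 7 and 9.** The two bonds at C1 (C1–C10 and C1–isopropenyl) are cut together. Carbamate 3 supplies C1 to C3, boronic ester 7 supplies C8 to C10 with C9 already configured, and isopropenyllithium 9 supplies the alkenyl group. The forward reaction has to create C1 as a single enantiomeric centre by lithiation–borylation and then exchange boron for isopropenyl with retention. A chiral diamine sets C1 independently of C9.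

**Fragments.** Carbamate 3 comes from diol 1 through 2. Boronic ester 7 comes from glycidyl ether 4 through 5 and 6 without touching its stereocentre. Reagent 9 comes from 8.

## Alternatives that were turned down

**Alternative 1:** Disconnection at C4–C5 with the enoate disguised as a β-keto ester. In the forward direction LiN(SiMe3)2 in THF at high dilution would turn the open-chain iodo β-keto ester A1 into its chelated lithium enolate. C4 would displace the primary iodide at C5 to give the ten-membered β-keto ester A2 (as its enol).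
- For it: the bond formed is sp3–sp3, the closure is irreversible, and the nucleophile is soft and well behaved.
- Against it: the electrophile is an unactivated primary iodide, so O-alkylation to a less strained twelve-membered enol ether and intermolecular alkylation compete. A2 still has oxygen on C3, so at least two more steps (enol sulfonate, reduction) are needed before the C3–H enoate exists, and their geometry must again come out ring-cis. The plan is also silent on C1.
- Comparison: on the ring closure itself this alternative is at least as strong as an intramolecular olefination. The chosen strategy offers instead an olefination that delivers the final enoate in one step, and a controlled answer to the C1/C9 relationship.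

**Alternative 2:** Disconnection at C7–C8 by reductive coupling. SmI2 would reduce the C7 aldehyde of keto aldehyde A3 to its ketyl, which adds to the C8 ketone inside a chelate of trivalent samarium with the C9 ether. This gives diol A4. Its C7 hydroxyl would later be sulfonylated and displaced by the C8 oxygen with inversion.
- For it: samarium pinacol couplings are among the most dependable medium-ring closures, and the ring and both oxirane carbons would be set in one step.
- Against it: the C8 ketone has oxygen on both α-carbons, the substrate class that SmI2 tends to deoxygenate. The enoate is exposed to the reductant. The required diol diastereomer rests on a chelate model and not on a reagent whose sense is known. Two further steps are needed to reach the oxirane. C1 is again not addressed.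
- Comparison: it is stronger on the ring-closing event. The chosen strategy offers a catalyst-controlled epoxidation of a simple allylic alcohol, whose facial sense is predictable, and the same number of steps or fewer.

**Alternative 3:** Disconnection at a relocated C2=C3 olefin. The second-generation Hoveyda–Grubbs catalyst would join the propenyl CH on C1 and the vinyl CH on C4 of polyene A5 with loss of propene. DBU in the same pot would then move the new olefin into conjugation to give diene ester A6.
- For it: the metathesis forms only a disubstituted olefin, it is catalytic and tolerant, and the geometry of the first-formed olefin does not matter.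
- Against it: A5 needs a C1 that carries two different alkenyl groups, a doubly allylic stereocentre that is harder to make and easier to lose (ruthenium hydride migration toward C1 would give a conjugated diene). In a ten-membered ring the conjugated position and its ring-cis geometry are reached only under thermodynamic control, which need not favour the enoate. A5 also holds four olefins and an extra C4 centre.
- Comparison: it is stronger on step and atom economy at the ring-closing stage. The chosen strategy offers that every double bond is made where it stays, and that C1 is made as a plain, configurationally robust CH.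

Key step: step 7

Remark: (+)-sparteine is treated as a purchasable reagent; the (+)-sparteine surrogate diamine would be used in the same way. Ring locants C1 to C11 as defined above are used for all intermediates.

## Route

Step 1
Reactants: 1 propane-1,3-diol
Product: 2 3-(tert-butyldimethylsilyloxy)propan-1-ol
Conditions: TBSCl (1 equiv), imidazole, 1 (4 equiv), THF, 0 °C to rt
Reagents that add atoms: tert-butyldimethylsilyl chloride, CC(C)(C)[Si](C)(C)Cl
Why: Statistical monosilylation of a cheap symmetrical diol used in excess; the silyl ether is inert to the alkyllithium chemistry that follows and can later be told apart from the hindered secondary silyl ether at C9.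

Step 2
Reactants: 2 3-(tert-butyldimethylsilyloxy)propan-1-ol
Product: 3 3-(tert-butyldimethylsilyloxy)propyl N,N-diisopropylcarbamate
Conditions: iPr2NCOCl, Et3N, CH2Cl2, reflux
Reagents that add atoms: N,N-diisopropylcarbamoyl chloride, CC(C)N(C(C)C)C(Cl)=O
Why: O-Carbamoylation of a primary alcohol; the hindered carbamate resists attack by s-BuLi, directs lithiation to its α-carbon (future C1) and later serves as the leaving group.

Step 3
Reactants: 4 (S)-benzyl glycidyl ether
Product: 5 (R)-1-(benzyloxy)-3-iodopropan-2-ol
Conditions: LiI, AcOH, THF, rt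
Reagents that add atoms: lithium iodide, [Li+].[I-]
Why: SN2 opening of the terminal epoxide at its unsubstituted carbon (future C10); the stereocentre (future C9) is not touched, and its descriptor changes only because iodine changes the priorities.

Step 4
Reactants: 5 (R)-1-(benzyloxy)-3-iodopropan-2-ol
Product: 6 (R)-[1-(benzyloxy)-3-iodopropan-2-yloxy](tert-butyl)dimethylsilane
Conditions: TBSOTf, 2,6-lutidine, CH2Cl2, −78 °C
Reagents that add atoms: tert-butyldimethylsilyl trifluoromethanesulfonate, CC(C)(C)[Si](C)(C)OS(=O)(=O)C(F)(F)F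
Why: Silylation of the secondary alcohol with a non-nucleophilic base at low temperature, which avoids re-closure of the iodohydrin to the epoxide.

Step 5
Reactants: 6 (R)-[1-(benzyloxy)-3-iodopropan-2-yloxy](tert-butyl)dimethylsilane
Product: 7 2-[(S)-3-(benzyloxy)-2-(tert-butyldimethylsilyloxy)propyl]-4,4,5,5-tetramethyl-1,3,2-dioxaborolane
Conditions: B2pin2, CuI (10 mol %), PPh3 (13 mol %), LiOMe, DMF, rt
Reagents that add atoms: bis(pinacolato)diboron, CC1(C)OB(OC1(C)C)B1OC(C)(C)C(C)(C)O1
Why: Copper-catalysed borylation of a primary alkyl iodide with a diboron reagent; the silyloxy group on the neighbouring carbon is a poor leaving group and the stereocentre is not involved.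

Step 6
Reactants: 8 2-bromopropene
Product: 9 isopropenyllithium (solution, used at once)
Conditions: t-BuLi (2 equiv), THF, −78 °C
Reagents that add atoms: tert-butyllithium, [Li]C(C)(C)C
Why: Bromine–lithium exchange on a vinyl bromide; the second equivalent destroys the tert-butyl bromide that is formed.

Step 7
Reactants: 3 3-(tert-butyldimethylsilyloxy)propyl N,N-diisopropylcarbamate; 7 2-[(S)-3-(benzyloxy)-2-(tert-butyldimethylsilyloxy)propyl]-4,4,5,5-tetramethyl-1,3,2-dioxaborolane; 9 isopropenyllithium
Product: 15 (2S,4S)-1-(benzyloxy)-2-(tert-butyldimethylsilyloxy)-4-[2-(tert-butyldimethylsilyloxy)ethyl]-5-methylhex-5-ene, via lithiated carbamate 10 (not isolated), via boronate complex 11 (not isolated), via secondary boronic ester 12 (not isolated), via isopropenyl boronate complex 13 (not isolated), via iodo boronic ester 14 (not isolated)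
Conditions: 3, s-BuLi, (+)-sparteine, Et2O, −78 °C, 5 h; 7, −78 °C, 1 h, then 35 °C, 16 h; THF, 9, −78 °C; I2, MeOH, −78 °C; NaOMe, MeOH, −78 °C to rt
Reagents that add atoms: none
Why: s-BuLi held by (+)-sparteine removes the pro-R hydrogen next to the carbamate oxygen of 3 (carbamate-directed, ligand-controlled deprotonation) and gives the configurationally stable (R)-organolithium 10 at −78 °C. 10 adds to the boron atom of 7 with retention to form complex 11, and on warming the C10 alkyl group shifts from boron to C1 anti to the departing carbamate (inversion at C1), which makes the C1–C10 bond in 12. Isopropenyllithium 9 then gives complex 13; iodine activates its alkene, C1 migrates from boron to carbon with retention (14), and NaOMe induces anti elimination of boron and iodine, which makes the C1–isopropenyl bond of 15. The closest known chemistry is the sparteine-mediated lithiation–borylation of primary alkyl carbamates with primary pinacol boronic esters and the Zweifel olefination of the resulting secondary boronic esters with α-substituted vinyllithiums, run here in one flask. No ring is closed. The single new stereocentre, C1, is set by the diamine alone (reagent control): every later event at C1 is stereospecific, so (+)-sparteine leads to (S)-C1, and C9, which comes unchanged from 4, has no influence. The step needs 1,2-migration in 11 to outrun β-elimination of the C9 silyloxy group, which the good carbamate leaving group and the bulky, weakly coordinating silyl ether favour, and it needs deprotonation only next to the carbamate, which the directing group secures.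

Step 8
Reactants: 15 (2S,4S)-1-(benzyloxy)-2-(tert-butyldimethylsilyloxy)-4-[2-(tert-butyldimethylsilyloxy)ethyl]-5-methylhex-5-ene
Product: 16 (2S,4S)-2-(tert-butyldimethylsilyloxy)-4-[2-(tert-butyldimethylsilyloxy)ethyl]-5-methylhex-5-en-1-ol (C8 alcohol)
Conditions: lithium 4,4′-di-tert-butylbiphenylide, THF, −78 °C; then H2O
Reagents that add atoms: none
Why: Single-electron reductive cleavage of the benzyl ether; the isolated 1,1-disubstituted alkene and the silyl ethers are not reduced at −78 °C, which is why hydrogenolysis is not used.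

Step 9
Reactants: 16 (2S,4S)-2-(tert-butyldimethylsilyloxy)-4-[2-(tert-butyldimethylsilyloxy)ethyl]-5-methylhex-5-en-1-ol
Product: 17 (2S,4S)-2-(tert-butyldimethylsilyloxy)-4-[2-(tert-butyldimethylsilyloxy)ethyl]-5-methylhex-5-enal (C8 aldehyde)
Conditions: Dess–Martin periodinane, NaHCO3, CH2Cl2, 0 °C to rt
Reagents that add atoms: none
Why: Buffered hypervalent-iodine oxidation of a primary alcohol; the α-silyloxy aldehyde is used directly so that C9 does not epimerise.

Step 10
Reactants: 18 tributyl(iodomethyl)stannane
Product: 19 tributyl[(4-methoxybenzyloxy)methyl]stannane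
Conditions: 4-MeOC6H4CH2OH, NaH, THF/DMF, 0 °C to rt
Reagents that add atoms: 4-methoxybenzyl alcohol, COc1ccc(CO)cc1
Why: Williamson etherification at the iodomethyl carbon gives the tin precursor of an α-alkoxymethyl carbanion; the oxidatively removable benzyl-type group is chosen so that C11–OH can later be freed beside silyl ethers.

Step 11
Reactants: 17 (2S,4S)-2-(tert-butyldimethylsilyloxy)-4-[2-(tert-butyldimethylsilyloxy)ethyl]-5-methylhex-5-enal; 19 tributyl[(4-methoxybenzyloxy)methyl]stannane
Product: 21 (3S,5S)-3-(tert-butyldimethylsilyloxy)-5-[2-(tert-butyldimethylsilyloxy)ethyl]-1-(4-methoxybenzyloxy)-6-methylhept-6-en-2-ol (both C8 epimers), via alkoxymethyllithium 20 (not isolated)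
Conditions: 19, n-BuLi, THF, −78 °C, 10 min; 17, −78 °C; H2O
Reagents that add atoms: none
Why: Tin–lithium exchange gives 20, which adds to the aldehyde at −78 °C faster than it rearranges and forms the C8–C11 bond. The configuration of the new carbinol is irrelevant because it is oxidised in the next step.

Step 12
Reactants: 21 (3S,5S)-3-(tert-butyldimethylsilyloxy)-5-[2-(tert-butyldimethylsilyloxy)ethyl]-1-(4-methoxybenzyloxy)-6-methylhept-6-en-2-ol
Product: 22 (3S,5S)-3-(tert-butyldimethylsilyloxy)-5-[2-(tert-butyldimethylsilyloxy)ethyl]-1-(4-methoxybenzyloxy)-6-methylhept-6-en-2-one (C8 ketone)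
Conditions: Dess–Martin periodinane, NaHCO3, CH2Cl2, rt
Reagents that add atoms: none
Why: Oxidation of the secondary alcohol under non-basic conditions gives the α-alkoxy α′-silyloxy ketone without enolisation toward C9.

Step 13
Reactants: 22 (3S,5S)-3-(tert-butyldimethylsilyloxy)-5-[2-(tert-butyldimethylsilyloxy)ethyl]-1-(4-methoxybenzyloxy)-6-methylhept-6-en-2-one; 23 (4-carboxybutyl)triphenylphosphonium bromide
Product: 25 (5E,7S,9S)-7-(tert-butyldimethylsilyloxy)-9-[2-(tert-butyldimethylsilyloxy)ethyl]-6-[(4-methoxybenzyloxy)methyl]-10-methylundeca-5,10-dienoic acid, via ylide 24 (not isolated)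
Conditions: 23, NaN(SiMe3)2 (2 equiv), THF, 0 °C; 22, THF/HMPA, −78 °C to rt; AcOH
Reagents that add atoms: none
Why: Wittig olefination of a ketone with a non-stabilised ylide; α-alkoxy ketones are the class for which the ylide substituent ends up cis to the alkoxymethyl carbon, here C6 cis to C11 ((E) by CIP), and the bulk of the branched silyloxy side at C9 pushes the same way. The carboxylate form of the ylide cannot acylate itself, and addition at low temperature should be faster than enolisation toward C9.

Step 14
Reactants: 25 (5E,7S,9S)-7-(tert-butyldimethylsilyloxy)-9-[2-(tert-butyldimethylsilyloxy)ethyl]-6-[(4-methoxybenzyloxy)methyl]-10-methylundeca-5,10-dienoic acid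
Product: 26 methyl (5E,7S,9S)-7-(tert-butyldimethylsilyloxy)-9-[2-(tert-butyldimethylsilyloxy)ethyl]-6-[(4-methoxybenzyloxy)methyl]-10-methylundeca-5,10-dienoate
Conditions: MeI, K2CO3, DMF, rt
Reagents that add atoms: iodomethane, CI
Why: O-Alkylation of the carboxylate gives the methyl ester of the target; no other group in 25 reacts with this mild base.

Step 15
Reactants: 26 methyl (5E,7S,9S)-7-(tert-butyldimethylsilyloxy)-9-[2-(tert-butyldimethylsilyloxy)ethyl]-6-[(4-methoxybenzyloxy)methyl]-10-methylundeca-5,10-dienoate
Product: 29 methyl (5E,7S,9S)-2-(diethoxyphosphoryl)-7-(tert-butyldimethylsilyloxy)-9-[2-(tert-butyldimethylsilyloxy)ethyl]-6-[(4-methoxybenzyloxy)methyl]-10-methylundeca-5,10-dienoate (both C4 epimers), via lithium enolate 27 (not isolated), via phosphonite ester 28 (not isolated)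
Conditions: LiN(iPr)2, THF, −78 °C; ClP(OEt)2, −78 °C to rt; H2O2 (30 %), 0 °C
Reagents that add atoms: diethyl chlorophosphite, CCOP(Cl)OCC; hydrogen peroxide, OO
Why: The ester enolate is phosphinylated at carbon by the trivalent phosphorus chloride and the phosphonite is oxidised to the phosphonate, a known route to α-phosphono esters. The C4 centre created here disappears in the olefination.

Step 16
Reactants: 29 methyl (5E,7S,9S)-2-(diethoxyphosphoryl)-7-(tert-butyldimethylsilyloxy)-9-[2-(tert-butyldimethylsilyloxy)ethyl]-6-[(4-methoxybenzyloxy)methyl]-10-methylundeca-5,10-dienoate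
Product: 30 methyl (5E,7S,9S)-2-(diethoxyphosphoryl)-6-(hydroxymethyl)-7-(tert-butyldimethylsilyloxy)-9-[2-(tert-butyldimethylsilyloxy)ethyl]-10-methylundeca-5,10-dienoate
Conditions: DDQ, CH2Cl2/pH 7 buffer, 0 °C
Reagents that add atoms: none
Why: Oxidative cleavage of the 4-methoxybenzyl ether frees only the C11 allylic hydroxyl; silyl ethers, phosphonate and alkenes are inert to buffered DDQ.

Step 17
Reactants: 30 methyl (5E,7S,9S)-2-(diethoxyphosphoryl)-6-(hydroxymethyl)-7-(tert-butyldimethylsilyloxy)-9-[2-(tert-butyldimethylsilyloxy)ethyl]-10-methylundeca-5,10-dienoate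
Product: 31 methyl 2-(diethoxyphosphoryl)-4-[(2R,3S)-3-(hydroxymethyl)-3-{(1S,3S)-1-(tert-butyldimethylsilyloxy)-3-[2-(tert-butyldimethylsilyloxy)ethyl]-4-methylpent-4-en-1-yl}oxiran-2-yl]butanoate ((7R,8S)-epoxy alcohol)
Conditions: Ti(OiPr)4 (0.3 equiv), L-(+)-diethyl tartrate (0.36 equiv), t-BuOOH, 4 Å MS, CH2Cl2, −20 °C
Reagents that add atoms: tert-butyl hydroperoxide, CC(C)(C)OO
Why: Sharpless asymmetric epoxidation: oxygen is delivered inside the titanium complex bound to the C11 hydroxyl, so only the allylic-alcohol olefin reacts and isopropenyl is left alone. L-(+)-Diethyl tartrate is the enantiomer that converts (E)-hex-2-en-1-ol into its (2S,3S)-epoxide; transposed to 30, with C6 on the side of the CH2OH group, this face gives the (7R,8S) oxirane, so C7 and C8 are set together by the catalyst and not by C9.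

Step 18
Reactants: 31 methyl 2-(diethoxyphosphoryl)-4-[(2R,3S)-3-(hydroxymethyl)-3-{(1S,3S)-1-(tert-butyldimethylsilyloxy)-3-[2-(tert-butyldimethylsilyloxy)ethyl]-4-methylpent-4-en-1-yl}oxiran-2-yl]butanoate
Product: 32 the C11 isobutyrate of 31, methyl 2-(diethoxyphosphoryl)-4-[(2R,3S)-3-[(2-methylpropanoyloxy)methyl]-3-{(1S,3S)-1-(tert-butyldimethylsilyloxy)-3-[2-(tert-butyldimethylsilyloxy)ethyl]-4-methylpent-4-en-1-yl}oxiran-2-yl]butanoate
Conditions: (iPrCO)2O, Et3N, DMAP (cat.), CH2Cl2, 0 °C
Reagents that add atoms: isobutyric anhydride, CC(C)C(=O)OC(=O)C(C)C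
Why: Acylation of the only free hydroxyl puts the final ester on C11 before any other oxygen is unmasked; the anhydride avoids chloride, which could open the oxirane.

Step 19
Reactants: 32 methyl 2-(diethoxyphosphoryl)-4-[(2R,3S)-3-[(2-methylpropanoyloxy)methyl]-3-{(1S,3S)-1-(tert-butyldimethylsilyloxy)-3-[2-(tert-butyldimethylsilyloxy)ethyl]-4-methylpent-4-en-1-yl}oxiran-2-yl]butanoate
Product: 33 the C3 alcohol, methyl 2-(diethoxyphosphoryl)-4-[(2R,3S)-3-[(2-methylpropanoyloxy)methyl]-3-{(1S,3S)-1-(tert-butyldimethylsilyloxy)-3-(2-hydroxyethyl)-4-methylpent-4-en-1-yl}oxiran-2-yl]butanoate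
Conditions: HF·pyridine, pyridine, THF, 0 °C
Reagents that add atoms: none
Why: A primary tert-butyldimethylsilyl ether is cleaved much faster than the secondary one at C9, which is shielded by the fully substituted C8; buffered fluoride should not open the electron-poor oxirane or touch the esters.

Step 20
Reactants: 33 methyl 2-(diethoxyphosphoryl)-4-[(2R,3S)-3-[(2-methylpropanoyloxy)methyl]-3-{(1S,3S)-1-(tert-butyldimethylsilyloxy)-3-(2-hydroxyethyl)-4-methylpent-4-en-1-yl}oxiran-2-yl]butanoate
Product: 34 the C3 aldehyde, methyl 2-(diethoxyphosphoryl)-4-[(2R,3S)-3-[(2-methylpropanoyloxy)methyl]-3-{(1S,3R)-1-(tert-butyldimethylsilyloxy)-4-methyl-3-(2-oxoethyl)pent-4-en-1-yl}oxiran-2-yl]butanoate (3R only through the change of priorities)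
Conditions: Dess–Martin periodinane, NaHCO3, CH2Cl2, rt
Reagents that add atoms: none
Why: Buffered oxidation of the primary alcohol; the aldehyde has no α-stereocentre and is taken on at once.

Step 21
Reactants: 34 methyl 2-(diethoxyphosphoryl)-4-[(2R,3S)-3-[(2-methylpropanoyloxy)methyl]-3-{(1S,3R)-1-(tert-butyldimethylsilyloxy)-4-methyl-3-(2-oxoethyl)pent-4-en-1-yl}oxiran-2-yl]butanoate
Product: 35 methyl (1R,4E,7S,9S,10S)-9-(tert-butyldimethylsilyloxy)-10-[(2-methylpropanoyloxy)methyl]-7-(prop-1-en-2-yl)-11-oxabicyclo[8.1.0]undec-4-ene-4-carboxylate (ring locants: 1S, 7R, 8S, 9S; C3=C4 ring-cis)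
Conditions: LiCl, DBU, MeCN, 1 mM (slow addition of 34), rt
Reagents that add atoms: none
Why: Intramolecular Horner–Wadsworth–Emmons olefination under LiCl/amine conditions closes the ten-membered ring at C3=C4. An α-substituted phosphonoacetate places the ester trans to the aldehyde-derived substituent (C2), which is also the ring-cis arrangement that a ten-membered ring accommodates best. High dilution disfavours oligomers, and the mild base leaves the oxirane and both esters alone.

Step 22
Reactants: 35 methyl (1R,4E,7S,9S,10S)-9-(tert-butyldimethylsilyloxy)-10-[(2-methylpropanoyloxy)methyl]-7-(prop-1-en-2-yl)-11-oxabicyclo[8.1.0]undec-4-ene-4-carboxylate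
Product: 36 methyl (1R,4E,7S,9S,10R)-9-hydroxy-10-[(2-methylpropanoyloxy)methyl]-7-(prop-1-en-2-yl)-11-oxabicyclo[8.1.0]undec-4-ene-4-carboxylate (10R only through the change of priorities)
Conditions: HF·pyridine, THF, 0 °C to rt
Reagents that add atoms: none
Why: Acidic fluoride removes the remaining silyl ether without generating an alkoxide, so neither migration of the isobutyryl group to C9 nor attack of C9–O on the oxirane is promoted.

Step 23
Reactants: 36 methyl (1R,4E,7S,9S,10R)-9-hydroxy-10-[(2-methylpropanoyloxy)methyl]-7-(prop-1-en-2-yl)-11-oxabicyclo[8.1.0]undec-4-ene-4-carboxylate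
Product: 37 methyl (1R,4E,7S,9S,10S)-9-acetoxy-10-[(2-methylpropanoyloxy)methyl]-7-(prop-1-en-2-yl)-11-oxabicyclo[8.1.0]undec-4-ene-4-carboxylate (target)
Conditions: Ac2O, pyridine, DMAP (cat.), CH2Cl2, 0 °C
Reagents that add atoms: acetic anhydride, CC(=O)OC(C)=O
Why: Acetylation of the secondary alcohol directly after its release completes the target; DMAP catalysis keeps the exposure of the free hydroxy oxirane short.

## Compound list

1 | propane-1,3-diol | OCCCO | starting material
2 | 3-(tert-butyldimethylsilyloxy)propan-1-ol | OCCCO[Si](C)(C)C(C)(C)C | intermediate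
3 | 3-(tert-butyldimethylsilyloxy)propyl N,N-diisopropylcarbamate | CC(C)N(C(C)C)C(=O)OCCCO[Si](C)(C)C(C)(C)C | intermediate
4 | (S)-benzyl glycidyl ether | C1[C@H](O1)COCc1ccccc1 | starting material
5 | (R)-1-(benzyloxy)-3-iodopropan-2-ol | IC[C@H](O)COCc1ccccc1 | intermediate
6 | (R)-[1-(benzyloxy)-3-iodopropan-2-yloxy](tert-butyl)dimethylsilane | IC[C@H](O[Si](C)(C)C(C)(C)C)COCc1ccccc1 | intermediate
7 | 2-[(S)-3-(benzyloxy)-2-(tert-butyldimethylsilyloxy)propyl]-4,4,5,5-tetramethyl-1,3,2-dioxaborolane | CC1(C)OB(C[C@H](O[Si](C)(C)C(C)(C)C)COCc2ccccc2)OC1(C)C | intermediate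
8 | 2-bromopropene | CC(Br)=C | starting material
9 | isopropenyllithium | [Li]C(C)=C | intermediate
10 | (R)-3-(tert-butyldimethylsilyloxy)-1-lithiopropyl N,N-diisopropylcarbamate (as its (+)-sparteine complex) | [Li][C@@H](OC(=O)N(C(C)C)C(C)C)CCO[Si](C)(C)C(C)(C)C | intermediate
11 | lithium boronate complex of 10 with 7 (boron bound to C1 and C10) | [Li+].CC1(C)O[B-](C[C@H](O[Si](C)(C)C(C)(C)C)COCc2ccccc2)([C@@H](OC(=O)N(C(C)C)C(C)C)CCO[Si](C)(C)C(C)(C)C)OC1(C)C | intermediate
12 | 2-[(2S,4S)-1-(benzyloxy)-2,6-bis(tert-butyldimethylsilyloxy)hexan-4-yl]-4,4,5,5-tetramethyl-1,3,2-dioxaborolane | CC1(C)OB(OC1(C)C)[C@@H](CCO[Si](C)(C)C(C)(C)C)C[C@H](O[Si](C)(C)C(C)(C)C)COCc1ccccc1 | intermediate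
13 | lithium isopropenyl boronate complex of 12 | [Li+].C=C(C)[B-]1(OC(C)(C)C(C)(C)O1)[C@@H](CCO[Si](C)(C)C(C)(C)C)C[C@H](O[Si](C)(C)C(C)(C)C)COCc1ccccc1 | intermediate
14 | β-iodo boronic ester (C1 bound to the former α-carbon of isopropenyl, which also carries CH3, CH2I and the boronate; that carbon as a mixture of epimers) | ICC(C)(B1OC(C)(C)C(C)(C)O1)[C@@H](CCO[Si](C)(C)C(C)(C)C)C[C@H](O[Si](C)(C)C(C)(C)C)COCc1ccccc1 | intermediate
15 | (2S,4S)-1-(benzyloxy)-2-(tert-butyldimethylsilyloxy)-4-[2-(tert-butyldimethylsilyloxy)ethyl]-5-methylhex-5-ene | C=C(C)[C@@H](CCO[Si](C)(C)C(C)(C)C)C[C@H](O[Si](C)(C)C(C)(C)C)COCc1ccccc1 | intermediate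
16 | (2S,4S)-2-(tert-butyldimethylsilyloxy)-4-[2-(tert-butyldimethylsilyloxy)ethyl]-5-methylhex-5-en-1-ol | C=C(C)[C@@H](CCO[Si](C)(C)C(C)(C)C)C[C@H](O[Si](C)(C)C(C)(C)C)CO | intermediate
17 | (2S,4S)-2-(tert-butyldimethylsilyloxy)-4-[2-(tert-butyldimethylsilyloxy)ethyl]-5-methylhex-5-enal | C=C(C)[C@@H](CCO[Si](C)(C)C(C)(C)C)C[C@H](O[Si](C)(C)C(C)(C)C)C=O | intermediate
18 | tributyl(iodomethyl)stannane | CCCC[Sn](CCCC)(CCCC)CI | starting material
19 | tributyl[(4-methoxybenzyloxy)methyl]stannane | CCCC[Sn](CCCC)(CCCC)COCc1ccc(OC)cc1 | intermediate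
20 | (4-methoxybenzyloxy)methyllithium | [Li]COCc1ccc(OC)cc1 | intermediate
21 | (3S,5S)-3-(tert-butyldimethylsilyloxy)-5-[2-(tert-butyldimethylsilyloxy)ethyl]-1-(4-methoxybenzyloxy)-6-methylhept-6-en-2-ol (both C2 epimers) | C=C(C)[C@@H](CCO[Si](C)(C)C(C)(C)C)C[C@H](O[Si](C)(C)C(C)(C)C)C(O)COCc1ccc(OC)cc1 | intermediate
22 | (3S,5S)-3-(tert-butyldimethylsilyloxy)-5-[2-(tert-butyldimethylsilyloxy)ethyl]-1-(4-methoxybenzyloxy)-6-methylhept-6-en-2-one | C=C(C)[C@@H](CCO[Si](C)(C)C(C)(C)C)C[C@H](O[Si](C)(C)C(C)(C)C)C(=O)COCc1ccc(OC)cc1 | intermediate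
23 | (4-carboxybutyl)triphenylphosphonium bromide | [Br-].OC(=O)CCCC[P+](c1ccccc1)(c1ccccc1)c1ccccc1 | starting material
24 | sodium 5-(triphenyl-λ5-phosphanylidene)pentanoate (carboxylate ylide) | [Na+].[O-]C(=O)CCCC=P(c1ccccc1)(c1ccccc1)c1ccccc1 | intermediate
25 | (5E,7S,9S)-7-(tert-butyldimethylsilyloxy)-9-[2-(tert-butyldimethylsilyloxy)ethyl]-6-[(4-methoxybenzyloxy)methyl]-10-methylundeca-5,10-dienoic acid | OC(=O)CCC/C=C(\COCc1ccc(OC)cc1)[C@@H](O[Si](C)(C)C(C)(C)C)C[C@H](CCO[Si](C)(C)C(C)(C)C)C(C)=C | intermediate
26 | methyl ester of 25 | COC(=O)CCC/C=C(\COCc1ccc(OC)cc1)[C@@H](O[Si](C)(C)C(C)(C)C)C[C@H](CCO[Si](C)(C)C(C)(C)C)C(C)=C | intermediate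
27 | lithium enolate of 26 (ketene acetal geometry not defined) | COC(O[Li])=CCC/C=C(\COCc1ccc(OC)cc1)[C@@H](O[Si](C)(C)C(C)(C)C)C[C@H](CCO[Si](C)(C)C(C)(C)C)C(C)=C | intermediate
28 | methyl (5E,7S,9S)-2-(diethoxyphosphanyl)-7-(tert-butyldimethylsilyloxy)-9-[2-(tert-butyldimethylsilyloxy)ethyl]-6-[(4-methoxybenzyloxy)methyl]-10-methylundeca-5,10-dienoate (C2 epimers) | COC(=O)C(CC/C=C(\COCc1ccc(OC)cc1)[C@@H](O[Si](C)(C)C(C)(C)C)C[C@H](CCO[Si](C)(C)C(C)(C)C)C(C)=C)P(OCC)OCC | intermediate
29 | methyl (5E,7S,9S)-2-(diethoxyphosphoryl)-7-(tert-butyldimethylsilyloxy)-9-[2-(tert-butyldimethylsilyloxy)ethyl]-6-[(4-methoxybenzyloxy)methyl]-10-methylundeca-5,10-dienoate (C2 epimers) | COC(=O)C(CC/C=C(\COCc1ccc(OC)cc1)[C@@H](O[Si](C)(C)C(C)(C)C)C[C@H](CCO[Si](C)(C)C(C)(C)C)C(C)=C)P(=O)(OCC)OCC | intermediate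
30 | methyl (5E,7S,9S)-2-(diethoxyphosphoryl)-6-(hydroxymethyl)-7-(tert-butyldimethylsilyloxy)-9-[2-(tert-butyldimethylsilyloxy)ethyl]-10-methylundeca-5,10-dienoate | COC(=O)C(CC/C=C(\CO)[C@@H](O[Si](C)(C)C(C)(C)C)C[C@H](CCO[Si](C)(C)C(C)(C)C)C(C)=C)P(=O)(OCC)OCC | intermediate
31 | methyl 2-(diethoxyphosphoryl)-4-[(2R,3S)-3-(hydroxymethyl)-3-{(1S,3S)-1-(tert-butyldimethylsilyloxy)-3-[2-(tert-butyldimethylsilyloxy)ethyl]-4-methylpent-4-en-1-yl}oxiran-2-yl]butanoate | COC(=O)C(CC[C@H]1O[C@]1(CO)[C@@H](O[Si](C)(C)C(C)(C)C)C[C@H](CCO[Si](C)(C)C(C)(C)C)C(C)=C)P(=O)(OCC)OCC | intermediate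
32 | methyl 2-(diethoxyphosphoryl)-4-[(2R,3S)-3-[(2-methylpropanoyloxy)methyl]-3-{(1S,3S)-1-(tert-butyldimethylsilyloxy)-3-[2-(tert-butyldimethylsilyloxy)ethyl]-4-methylpent-4-en-1-yl}oxiran-2-yl]butanoate | COC(=O)C(CC[C@H]1O[C@]1(COC(=O)C(C)C)[C@@H](O[Si](C)(C)C(C)(C)C)C[C@H](CCO[Si](C)(C)C(C)(C)C)C(C)=C)P(=O)(OCC)OCC | intermediate
33 | methyl 2-(diethoxyphosphoryl)-4-[(2R,3S)-3-[(2-methylpropanoyloxy)methyl]-3-{(1S,3S)-1-(tert-butyldimethylsilyloxy)-3-(2-hydroxyethyl)-4-methylpent-4-en-1-yl}oxiran-2-yl]butanoate | COC(=O)C(CC[C@H]1O[C@]1(COC(=O)C(C)C)[C@@H](O[Si](C)(C)C(C)(C)C)C[C@H](CCO)C(C)=C)P(=O)(OCC)OCC | intermediate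
34 | methyl 2-(diethoxyphosphoryl)-4-[(2R,3S)-3-[(2-methylpropanoyloxy)methyl]-3-{(1S,3R)-1-(tert-butyldimethylsilyloxy)-4-methyl-3-(2-oxoethyl)pent-4-en-1-yl}oxiran-2-yl]butanoate | COC(=O)C(CC[C@H]1O[C@]1(COC(=O)C(C)C)[C@@H](O[Si](C)(C)C(C)(C)C)C[C@H](CC=O)C(C)=C)P(=O)(OCC)OCC | intermediate
35 | methyl (1R,4E,7S,9S,10S)-9-(tert-butyldimethylsilyloxy)-10-[(2-methylpropanoyloxy)methyl]-7-(prop-1-en-2-yl)-11-oxabicyclo[8.1.0]undec-4-ene-4-carboxylate | C=C(C)[C@H]1C/C=C(/C(=O)OC)CC[C@H]2O[C@]2(COC(=O)C(C)C)[C@@H](O[Si](C)(C)C(C)(C)C)C1 | intermediate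
36 | methyl (1R,4E,7S,9S,10R)-9-hydroxy-10-[(2-methylpropanoyloxy)methyl]-7-(prop-1-en-2-yl)-11-oxabicyclo[8.1.0]undec-4-ene-4-carboxylate | C=C(C)[C@H]1C/C=C(/C(=O)OC)CC[C@H]2O[C@]2(COC(=O)C(C)C)[C@@H](O)C1 | intermediate
37 | methyl (1R,4E,7S,9S,10S)-9-acetoxy-10-[(2-methylpropanoyloxy)methyl]-7-(prop-1-en-2-yl)-11-oxabicyclo[8.1.0]undec-4-ene-4-carboxylate | C=C(C)[C@H]1C/C=C(/C(=O)OC)CC[C@H]2O[C@]2(COC(=O)C(C)C)[C@@H](OC(C)=O)C1 | target

## Step count and least certain steps

Total step count: 23. Longest linear sequence: 19 steps, from 4 to 37 (steps 3 to 5, 7 to 9 and 11 to 23).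

**Step 7 (key step).**
- What may go wrong: loss of the C9 silyloxy group by β-elimination from complex 11 before the 1,2-shift; incomplete formation of the second boronate because the hindered secondary boronic ester meets the α-branched vinyllithium in a medium that still holds diamine and lithium carbamate; and lower enantiomeric purity at C1 if deprotonation is incomplete.
- Fallback: the assembly is staged and the carbenoid is generated by transmetalation. It sets out from 3. Lithiation with s-BuLi/(+)-sparteine and quenching with Bu3SnCl gives (R)-3-(tert-butyldimethylsilyloxy)-1-(tributylstannyl)propyl N,N-diisopropylcarbamate F1, which can be purified and checked for enantiomeric purity. n-BuLi in Et2O at −78 °C regenerates 10 free of diamine. Addition of 7 and migration promoted by MgBr2·OEt2 at lower temperature then give 12, which is isolated. A separate Zweifel step with isopropenylmagnesium bromide in THF/DMSO, I2 and NaOMe returns to the route at 15.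

**Step 13.**
- What may go wrong: poor control of the C7=C8 geometry, because the ketone has oxygen on both α-carbons, and epimerisation at C9 by enolisation under the basic ylide.
- Fallback: a Horner–Wittig sequence in which the geometry is fixed by separation and stereospecific elimination. It sets out from 22 and 23. Alkaline hydrolysis of 23 (NaOH, H2O, heat) gives 5-(diphenylphosphoryl)pentanoic acid F2. Its dilithio derivative (n-BuLi, 2 equiv, THF, −78 °C) adds to 22. The adduct with the required relative configuration at C7/C8, (5R,6R,7S,9S)-7-(tert-butyldimethylsilyloxy)-9-[2-(tert-butyldimethylsilyloxy)ethyl]-5-(diphenylphosphoryl)-6-hydroxy-6-[(4-methoxybenzyloxy)methyl]-10-methylundec-10-enoic acid F3 (its 5S,6S isomer serves equally), is separated by chromatography. Syn elimination with NaH in DMF then returns to the route at 25.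

**Step 17.**
- What may go wrong: opposed double diastereodifferentiation, if the C9 centre works against the catalyst, and slow turnover if the phosphoryl group ties up titanium. Raising the catalyst to a full equivalent is the first adjustment.
- Fallback: the epoxidation is moved behind the ring closure, where no phosphonate is left and the olefin is held in the ring. It sets out from 29.
  - HF·pyridine gives the C3 alcohol, methyl (5E,7S,9S)-2-(diethoxyphosphoryl)-7-(tert-butyldimethylsilyloxy)-9-(2-hydroxyethyl)-6-[(4-methoxybenzyloxy)methyl]-10-methylundeca-5,10-dienoate F4.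
  - Dess–Martin oxidation gives the corresponding C3 aldehyde F5.
  - LiCl/DBU at high dilution gives the ten-membered (3E,7E)-diene ester with C11–O-(4-methoxybenzyl) and C9–O-silyl groups F6.
  - DDQ gives the ring allylic alcohol F7.
  - Ti(OiPr)4, L-(+)-diethyl tartrate and t-BuOOH give the ring epoxy alcohol, methyl (1R,4E,7S,9S,10S)-9-(tert-butyldimethylsilyloxy)-10-(hydroxymethyl)-7-(prop-1-en-2-yl)-11-oxabicyclo[8.1.0]undec-4-ene-4-carboxylate F8.
  - Acylation with isobutyric anhydride returns to the route at 35.

**Step 21.**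
- What may go wrong: intermolecular olefination to a cyclic dimer and oligomers outrunning closure of the strained ring, reversal of the addition step, and, less likely, attack of the phosphonate carbanion on the oxirane.
- Fallback: the C3=C4 bond is closed by olefin metathesis, where loss of ethene makes closure irreversible and the catalyst can return oligomers to the monomeric ring. It sets out from 33.
  - K2CO3 and aqueous formaldehyde turn the phosphonate into the α-methylene ester, methyl 4-[(2R,3S)-3-[(2-methylpropanoyloxy)methyl]-3-{(1S,3S)-1-(tert-butyldimethylsilyloxy)-3-(2-hydroxyethyl)-4-methylpent-4-en-1-yl}oxiran-2-yl]-2-methylidenebutanoate F9.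
  - Dess–Martin oxidation gives the C3 aldehyde F10.
  - Methylenation with Ph3P=CH2 at −78 °C gives the terminal alkene (allyl group on C1) F11.
  - The second-generation Hoveyda–Grubbs catalyst in toluene at 80 °C and high dilution returns to the route at 35.

## Further compounds

F1 | step 7 | (R)-3-(tert-butyldimethylsilyloxy)-1-(tributylstannyl)propyl N,N-diisopropylcarbamate | CCCC[Sn](CCCC)(CCCC)[C@@H](OC(=O)N(C(C)C)C(C)C)CCO[Si](C)(C)C(C)(C)C
F2 | step 13 | 5-(diphenylphosphoryl)pentanoic acid | OC(=O)CCCCP(=O)(c1ccccc1)c1ccccc1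
F3 | step 13 | (5R,6R,7S,9S)-7-(tert-butyldimethylsilyloxy)-9-[2-(tert-butyldimethylsilyloxy)ethyl]-5-(diphenylphosphoryl)-6-hydroxy-6-[(4-methoxybenzyloxy)methyl]-10-methylundec-10-enoic acid | OC(=O)CCC[C@@H](P(=O)(c1ccccc1)c1ccccc1)[C@@](O)(COCc1ccc(OC)cc1)[C@@H](O[Si](C)(C)C(C)(C)C)C[C@H](CCO[Si](C)(C)C(C)(C)C)C(C)=C
F4 | step 17 | methyl (5E,7S,9S)-2-(diethoxyphosphoryl)-7-(tert-butyldimethylsilyloxy)-9-(2-hydroxyethyl)-6-[(4-methoxybenzyloxy)methyl]-10-methylundeca-5,10-dienoate | COC(=O)C(CC/C=C(\COCc1ccc(OC)cc1)[C@@H](O[Si](C)(C)C(C)(C)C)C[C@H](CCO)C(C)=C)P(=O)(OCC)OCC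
F5 | step 17 | methyl (5E,7S,9R)-2-(diethoxyphosphoryl)-7-(tert-butyldimethylsilyloxy)-6-[(4-methoxybenzyloxy)methyl]-10-methyl-9-(2-oxoethyl)undeca-5,10-dienoate | COC(=O)C(CC/C=C(\COCc1ccc(OC)cc1)[C@@H](O[Si](C)(C)C(C)(C)C)C[C@H](CC=O)C(C)=C)P(=O)(OCC)OCC
F6 | step 17 | ten-membered (3E,7E)-diene methyl ester, (1S,9S), with 9-(tert-butyldimethylsilyloxy) and C11–O-(4-methoxybenzyl) | C=C(C)[C@H]1C/C=C(/C(=O)OC)CC/C=C(\COCc2ccc(OC)cc2)[C@@H](O[Si](C)(C)C(C)(C)C)C1
F7 | step 17 | ten-membered (3E,7E)-diene methyl ester, (1S,9S), with 9-(tert-butyldimethylsilyloxy) and free C11 hydroxyl | C=C(C)[C@H]1C/C=C(/C(=O)OC)CC/C=C(\CO)[C@@H](O[Si](C)(C)C(C)(C)C)C1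
F8 | step 17 | methyl (1R,4E,7S,9S,10S)-9-(tert-butyldimethylsilyloxy)-10-(hydroxymethyl)-7-(prop-1-en-2-yl)-11-oxabicyclo[8.1.0]undec-4-ene-4-carboxylate | C=C(C)[C@H]1C/C=C(/C(=O)OC)CC[C@H]2O[C@]2(CO)[C@@H](O[Si](C)(C)C(C)(C)C)C1
F9 | step 21 | methyl 4-[(2R,3S)-3-[(2-methylpropanoyloxy)methyl]-3-{(1S,3S)-1-(tert-butyldimethylsilyloxy)-3-(2-hydroxyethyl)-4-methylpent-4-en-1-yl}oxiran-2-yl]-2-methylidenebutanoate | COC(=O)C(=C)CC[C@H]1O[C@]1(COC(=O)C(C)C)[C@@H](O[Si](C)(C)C(C)(C)C)C[C@H](CCO)C(C)=C
F10 | step 21 | methyl 4-[(2R,3S)-3-[(2-methylpropanoyloxy)methyl]-3-{(1S,3R)-1-(tert-butyldimethylsilyloxy)-4-methyl-3-(2-oxoethyl)pent-4-en-1-yl}oxiran-2-yl]-2-methylidenebutanoate | COC(=O)C(=C)CC[C@H]1O[C@]1(COC(=O)C(C)C)[C@@H](O[Si](C)(C)C(C)(C)C)C[C@H](CC=O)C(C)=C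
F11 | step 21 | methyl 4-[(2R,3S)-3-[(2-methylpropanoyloxy)methyl]-3-{(1S,3S)-1-(tert-butyldimethylsilyloxy)-4-methyl-3-(prop-2-en-1-yl)pent-4-en-1-yl}oxiran-2-yl]-2-methylidenebutanoate | COC(=O)C(=C)CC[C@H]1O[C@]1(COC(=O)C(C)C)[C@@H](O[Si](C)(C)C(C)(C)C)C[C@H](CC=C)C(C)=C
A1 | alternative 1 | open-chain β-keto ester (C3 ketone, C4 ester) with primary iodide at C5, C9 triethylsilyl ether, C11 tert-butyldimethylsilyl ether | COC(=O)CC(=O)C[C@H](C(C)=C)C[C@H](O[Si](CC)(CC)CC)/C(CO[Si](C)(C)C(C)(C)C)=C/CCI
A2 | alternative 1 | ten-membered β-keto ester, drawn as its enol | CC(=C)[C@H]1C/C(O)=C(/C(=O)OC)CC/C=C(\CO[Si](C)(C)C(C)(C)C)[C@@H](O[Si](CC)(CC)CC)C1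
A3 | alternative 2 | open-chain C7 aldehyde / C8 ketone carrying the C3=C4 enoate, C9 4-methoxybenzyl ether, C11 tert-butyldimethylsilyl ether | O=CCC/C(C(=O)OC)=C\C[C@H](C(C)=C)C[C@H](OCc1ccc(OC)cc1)C(=O)CO[Si](C)(C)C(C)(C)C
A4 | alternative 2 | ten-membered C7,C8-diol | C=C(C)[C@H]1C/C=C(/C(=O)OC)CC[C@H](O)[C@@](O)(CO[Si](C)(C)C(C)(C)C)[C@@H](OCc2ccc(OC)cc2)C1
A5 | alternative 3 | open-chain polyene with propenyl and isopropenyl on C1 and vinyl on C4 (either C4 epimer) | C/C=C/[C@H](C(C)=C)C[C@H](O[Si](CC)(CC)CC)/C(CO[Si](C)(C)C(C)(C)C)=C/CCC(C=C)C(=O)OC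
A6 | alternative 3 | ten-membered diene ester with ring-cis C3=C4 enoate and C7=C8 olefin | C=C(C)[C@H]1C/C=C(/C(=O)OC)CC/C=C(\CO[Si](C)(C)C(C)(C)C)[C@@H](O[Si](CC)(CC)CC)C1
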